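## Retrosynthetic overview

1. Target 12 ⇐ acetate 11 (methanolysis) ⇐ skipped diene 10. A transpositional bis-allylic C–H acetoxylation forms the primary C–O bond and, in the same event, the (3'E)-trisubstituted olefin of the triene (key step).
2. 10 ⇐ terminal alkyne 6 + 4-allylbutenolide 9, by Alder-ene coupling, which builds the 2-alkyl-1,4-diene and the (1'E) olefin.
3. 6 ⇐ iodide 5 ⇐ alcohol 4 ⇐ ester 3 ⇐ (+)-sclareolide 1. Acid opening of the lactone gives the tetrasubstituted ring olefin; both stereocentres come from 1.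
4. 9 ⇐ 4-bromofuran-2(5H)-one 7 + allyltributylstannane 8 (Stille allylation).
5. Rings: none is built. The trans-decalin (rings A and B) comes intact from 1 and the butenolide (ring C) from 7; only the lactone ring of 1 is opened.

Assumption: 1, 7 and 8 are purchased.

Abbreviations: Dec = (4aS,8aS)-2,5,5,8a-tetramethyl-3,4,4a,5,6,7,8,8a-octahydronaphthalen-1-yl (trans-fused, ring double bond between C-1 and C-2). Chain locants run from 1' (carbon on the furanone) to 6' (carbon on Dec).

## Route

Step 1
Reactants: 1 (+)-sclareolide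
Product: 3 methyl (Dec)acetate, via (Dec)acetic acid 2 (not isolated)
Conditions: conc. H2SO4 (2 equiv), MeOH, reflux, 24 h; AgNO3–silica chromatography
Reagents that add atoms: methanol (CO)
Why: Acid-mediated alkyl–oxygen ionisation of the tertiary lactone (E1 ring opening) under equilibrating conditions should favour the tetrasubstituted ring-olefin acid, which is trapped by Fischer esterification; C-4a and C-8a of sclareolide are not touched.

Step 2
Reactants: 3 methyl (Dec)acetate
Product: 4 2-(Dec)ethan-1-ol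
Conditions: LiAlH4, THF, 0 °C to rt
Reagents that add atoms: none
Why: Hydride reduction of the ester to the primary alcohol; the isolated tetrasubstituted olefin is inert.

Step 3
Reactants: 4 2-(Dec)ethan-1-ol
Product: 5 2-(Dec)ethyl iodide
Conditions: PPh3, I2, imidazole, CH2Cl2, 0 °C to rt
Reagents that add atoms: iodine (II)
Why: Appel-type iodination, SN2 displacement of the alkoxyphosphonium by iodide at the primary carbon.

Step 4
Reactants: 5 2-(Dec)ethyl iodide
Product: 6 4-(Dec)but-1-yne
Conditions: LiC≡CH·H2NCH2CH2NH2 (2 equiv), DMSO, 15 °C to rt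
Reagents that add atoms: lithium acetylide–ethylenediamine complex ([Li+].[C-]#C.NCCN)
Why: SN2 alkylation of lithium acetylide by a primary iodide in DMSO, where substitution normally outruns E2.

Step 5
Reactants: 7 4-bromofuran-2(5H)-one; 8 allyltributylstannane
Product: 9 4-(prop-2-en-1-yl)furan-2(5H)-one
Conditions: Pd2(dba)3 (2.5 mol %), tri(2-furyl)phosphine (10 mol %), THF, 60 °C
Reagents that add atoms: none
Why: Stille coupling — oxidative addition of the vinylogous acyl bromide to zerovalent palladium, allyl transfer from tin and reductive elimination under neutral conditions that leave the allyl group unconjugated.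

Step 6
Reactants: 6 4-(Dec)but-1-yne; 9 4-(prop-2-en-1-yl)furan-2(5H)-one
Product: 10 4-[(1E)-4-methylidene-6-(Dec)hex-1-en-1-yl]furan-2(5H)-one
Conditions: [CpRu(MeCN)3]PF6 (10 mol %), acetone, rt
Reagents that add atoms: none
Why: Alder-ene (alkene–alkyne) coupling through a ruthenacyclopentene, β-hydride elimination of the allylic hydrogen next to the butenolide and reductive elimination; an unhindered terminal alkyne favours the branched 1,4-diene with an (E) olefin, and the tetrasubstituted ring olefin does not bind.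

Step 7
Reactants: 10 4-[(1E)-4-methylidene-6-(Dec)hex-1-en-1-yl]furan-2(5H)-one
Product: 11 (2E,4E)-2-[2-(Dec)ethyl]-5-(5-oxo-2,5-dihydrofuran-3-yl)penta-2,4-dien-1-yl acetate
Conditions: Pd(OAc)2 (10 mol %), 1,2-bis(phenylsulfinyl)ethane (10 mol %), 2,6-dimethyl-1,4-benzoquinone (2 equiv), AcOH (10 equiv), 1,4-dioxane, 45 °C
Reagents that add atoms: acetic acid (CC(=O)O)
Why: Proposed new method: transpositional bis-allylic C–H acetoxylation of a 2-alkyl-1,4-diene — electrophilic divalent palladium bound to the unhindered 1,1-disubstituted olefin cleaves, with acetate as internal base, the doubly allylic and vinylogously acidified C-3'–H to a π-allyl (pentadienyl) palladium species; quinone-promoted C–O bond formation should occur at the unsubstituted CH2 terminus, which is the least hindered, the farthest from the electron-poor butenolide and the only site giving the fully conjugated trienyl lactone (a branched acetate, if formed, would be funnelled to 11 by the known palladium-mediated [3,3] acetate shift); the (E)-trisubstituted olefin follows from the favoured syn placement of the dienyl group on the π-allyl, which puts it cis to the CH2CH2Dec arm and trans to CH2OAc; the closest known reaction types are the linear allylic C–H acetoxylation of monosubstituted terminal olefins with Pd(OAc)2/bis-sulfoxide/benzoquinone and the bis-allylic C–H alkylation of 1,4-dienes with Pd(OAc)2, neither shown for C–O formation with transposition on a 1,1-disubstituted olefin.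

Step 8
Reactants: 11 (2E,4E)-2-[2-(Dec)ethyl]-5-(5-oxo-2,5-dihydrofuran-3-yl)penta-2,4-dien-1-yl acetate
Product: 12 4-[(1E,3E)-4-(hydroxymethyl)-6-(Dec)hexa-1,3-dien-1-yl]furan-2(5H)-one
Conditions: K2CO3 (0.3 equiv), MeOH, 0 °C, argon
Reagents that add atoms: none
Why: Base-catalysed transesterification (Zemplén-type methanolysis) of the primary allylic acetate is much faster at 0 °C than any reaction of the butenolide and does not touch the olefin geometry.

## Compound list

1 | (+)-sclareolide, (3aR,5aS,9aS,9bR)-3a,6,6,9a-tetramethyldecahydronaphtho[2,1-b]furan-2(1H)-one | O=C1C[C@H]2[C@@](C)(CC[C@H]3C(C)(C)CCC[C@]23C)O1 | starting material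
2 | (Dec)acetic acid, 2-[(4aS,8aS)-2,5,5,8a-tetramethyl-3,4,4a,5,6,7,8,8a-octahydronaphthalen-1-yl]acetic acid | CC1=C(CC(=O)O)[C@@]2(C)CCCC(C)(C)[C@@H]2CC1 | intermediate (not isolated)
3 | methyl (Dec)acetate | CC1=C(CC(=O)OC)[C@@]2(C)CCCC(C)(C)[C@@H]2CC1 | intermediate
4 | 2-(Dec)ethan-1-ol | CC1=C(CCO)[C@@]2(C)CCCC(C)(C)[C@@H]2CC1 | intermediate
5 | 2-(Dec)ethyl iodide, (4aS,8aS)-1-(2-iodoethyl)-2,5,5,8a-tetramethyl-3,4,4a,5,6,7,8,8a-octahydronaphthalene | CC1=C(CCI)[C@@]2(C)CCCC(C)(C)[C@@H]2CC1 | intermediate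
6 | 4-(Dec)but-1-yne | CC1=C(CCC#C)[C@@]2(C)CCCC(C)(C)[C@@H]2CC1 | intermediate
7 | 4-bromofuran-2(5H)-one | O=C1C=C(Br)CO1 | starting material
8 | allyltributylstannane | C=CC[Sn](CCCC)(CCCC)CCCC | starting material
9 | 4-(prop-2-en-1-yl)furan-2(5H)-one | C=CCC1=CC(=O)OC1 | intermediate
10 | 4-[(1E)-4-methylidene-6-(Dec)hex-1-en-1-yl]furan-2(5H)-one | CC1=C(CCC(=C)C/C=C/C2=CC(=O)OC2)[C@@]2(C)CCCC(C)(C)[C@@H]2CC1 | intermediate
11 | (2E,4E)-2-[2-(Dec)ethyl]-5-(5-oxo-2,5-dihydrofuran-3-yl)penta-2,4-dien-1-yl acetate | CC1=C(CC/C(=C\C=C\C2=CC(=O)OC2)COC(C)=O)[C@@]2(C)CCCC(C)(C)[C@@H]2CC1 | intermediate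
12 | 4-[(1E,3E)-4-(hydroxymethyl)-6-(Dec)hexa-1,3-dien-1-yl]furan-2(5H)-one (CNP0232848.5) | CC1=C(CC/C(=C\C=C\C2=CC(=O)OC2)CO)[C@@]2(C)CCCC(C)(C)[C@@H]2CC1 | target

## Step count and risks

Total step count: 8. Longest linear sequence: 7 (steps 1, 2, 3, 4, 6, 7, 8).

The three steps most likely to fail:

**Step 7 (proposed new method).** The risks are no C–H cleavage at the 1,1-disubstituted olefin, acetate delivery at the wrong terminus, or erosion of the trisubstituted olefin geometry. The fallback uses known chemistry, sets out from 6 (with 7) and comes back at 12.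
- Haloboration of 6 with 9-iodo-9-borabicyclo[3.3.1]nonane (pentane, −20 °C) gives the (Z)-2-iodoalkenylborane F7, which is not isolated.
- AcOH protodeboronates it to 2-iodo-4-(Dec)but-1-ene F8.
- Heck reaction of 7 with acrolein (Pd(OAc)2, NaHCO3, Bu4NCl, DMF, 50 °C) gives (2E)-3-(5-oxo-2,5-dihydrofuran-3-yl)prop-2-enal F9.
- Nozaki–Hiyama–Kishi coupling of F8 with F9 (CrCl2, 2 mol % NiCl2, DMSO, rt) gives the bis-allylic alcohol 4-[(1E)-3-hydroxy-4-methylidene-6-(Dec)hex-1-en-1-yl]furan-2(5H)-one F10.
- O3ReOSiPh3 (5 mol %, Et2O, −50 to 0 °C) then effects the 1,3-transposition of the hydroxyl through a chair-like perrhenate ester with the dienyl group equatorial. This forms the same C–O bond and the (3'E) olefin, driven by conjugation, and gives 12 directly.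

**Step 6.** The risks are a linear Alder-ene isomer and migration of the allyl double bond of 9. The fallback sets out from 5 (with 7) and comes back at 10.
- Stille mono-coupling of 7 with (E)-1,2-bis(tributylstannyl)ethene (3 equiv, Pd(PPh3)4, toluene, 80 °C) gives 4-[(E)-2-(tributylstannyl)ethenyl]furan-2(5H)-one F4.
- Allyl–vinyl Stille coupling of F4 with 2,3-dibromopropene (Pd2(dba)3, AsPh3, THF, 50 °C) gives 4-[(1E)-4-bromopenta-1,4-dien-1-yl]furan-2(5H)-one F5; the allylic bromide reacts and the vinylic one stays.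
- Iodide 5 is converted with Zn dust and LiCl in THF into [2-(Dec)ethyl]zinc iodide F6.
- Negishi coupling of F6 with F5 (PdCl2(dppf), THF, rt) gives 10.

**Step 1.** The risks are an inseparable mixture of ring-olefin isomers or acid-induced skeletal rearrangement. The fallback sets out from 1 and comes back at 4.
- α-Selenenylation (LiN(iPr)2, PhSeBr, THF, −78 °C) from the open α-face gives 1-(phenylselanyl)sclareolide F1.
- H2O2/pyridine (CH2Cl2, 0 °C) oxidises it to the selenoxide F2, which loses PhSeOH by syn-elimination towards the cis 9b-hydrogen to give 9(11)-dehydrosclareolide F3.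
- SmI2 (THF–HMPA, t-BuOH, −78 °C) cleaves the allylic C–O bond of this butenolide reductively. α-Protonation of the resulting dienolate places the double bond regiospecifically at the tetrasubstituted position and gives acid 2, isolated this time.
- LiAlH4 (THF, reflux) reduces 2 directly to 4.

Further compounds
F1 | step 1 | 1-(phenylselanyl)sclareolide, (3aR,5aS,9aS,9bR)-3a,6,6,9a-tetramethyl-1-(phenylselanyl)decahydronaphtho[2,1-b]furan-2(1H)-one (C-1 configuration not defined) | O=C1C([Se]c2ccccc2)[C@H]2[C@@](C)(CC[C@H]3C(C)(C)CCC[C@]23C)O1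
F2 | step 1 | 1-(phenylseleninyl)sclareolide (selenoxide of F1) | O=C1C([Se](=O)c2ccccc2)[C@H]2[C@@](C)(CC[C@H]3C(C)(C)CCC[C@]23C)O1
F3 | step 1 | 9(11)-dehydrosclareolide, (3aR,5aS,9aS)-3a,6,6,9a-tetramethyl-4,5,5a,6,7,8,9,9a-octahydronaphtho[2,1-b]furan-2(3aH)-one | O=C1C=C2[C@@](C)(CC[C@H]3C(C)(C)CCC[C@]23C)O1
F4 | step 6 | 4-[(E)-2-(tributylstannyl)ethenyl]furan-2(5H)-one | CCCC[Sn](CCCC)(CCCC)/C=C/C1=CC(=O)OC1
F5 | step 6 | 4-[(1E)-4-bromopenta-1,4-dien-1-yl]furan-2(5H)-one | C=C(Br)C/C=C/C1=CC(=O)OC1
F6 | step 6 | [2-(Dec)ethyl]zinc iodide | CC1=C(CC[Zn]I)[C@@]2(C)CCCC(C)(C)[C@@H]2CC1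
F7 | step 7 | 9-[(1Z)-2-iodo-4-(Dec)but-1-en-1-yl]-9-borabicyclo[3.3.1]nonane | CC1=C(CC/C(I)=C/B2C3CCCC2CCC3)[C@@]2(C)CCCC(C)(C)[C@@H]2CC1
F8 | step 7 | 2-iodo-4-(Dec)but-1-ene | CC1=C(CCC(I)=C)[C@@]2(C)CCCC(C)(C)[C@@H]2CC1
F9 | step 7 | (2E)-3-(5-oxo-2,5-dihydrofuran-3-yl)prop-2-enal | O=C/C=C/C1=CC(=O)OC1
F10 | step 7 | 4-[(1E)-3-hydroxy-4-methylidene-6-(Dec)hex-1-en-1-yl]furan-2(5H)-one (carbinol configuration not defined) | CC1=C(CCC(=C)C(O)/C=C/C2=CC(=O)OC2)[C@@]2(C)CCCC(C)(C)[C@@H]2CC1
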